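**Strategy.** Ring A (C1–C6 of the spiro[5.5]undecene) is read as a masked 5,5-dimethylcyclohexane-1,3-dione: C1 and C3 are the former carbonyls, C2 the acetyl methyl between them and C5 the β-carbon of an isopropylidene acceptor. A one-pot Michael–Dieckmann annulation of an isopropylidene acetoacetate with the enolate of ethyl acetate therefore forges C4–C5 and C2–C3 together and leaves C6 as an allyl β-keto ester carbon. That ester is traded for an exocyclic methylene, on which an enantioselective spirocyclising Diels–Alder reaction with isoprene builds ring B and the quaternary centre; methyl addition, anti-halogenation of ring B and bromination/reduction of the enone finish the target.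

Key step: step 2

Remark: locants C1–C11 are those of the target named as a spiro[5.5]undec-1-en-3-ol (C6 is the spiro carbon); the hand of the chiral acid in step 5 is assumed to be the one that delivers the (6S) spirocycle 10, since the sense of induction cannot be derived from first principles for this enone.

**Step 1**
Reactants: 1 prop-2-en-1-yl 3-oxobutanoate (allyl acetoacetate); 2 acetone
Product: 3 prop-2-en-1-yl 2-acetyl-3-methylbut-2-enoate
Conditions: Ac2O, ZnCl2 (cat.), acetone (excess), reflux
Reagents that add atoms: none
Why: Knoevenagel condensation of the active methylene of 1 with acetone, driven by acetic anhydride as water scavenger (the variant used for isopropylidene malonates), should give the tetrasubstituted alkylidene acetoacetate; no stereocentre is formed.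

**Step 2**
Reactants: 3 prop-2-en-1-yl 2-acetyl-3-methylbut-2-enoate; 4 ethyl acetate
Product: 6 prop-2-en-1-yl 2,2-dimethyl-4,6-dioxocyclohexane-1-carboxylate, via keto diester Michael adduct 5 (not isolated)
Conditions: LDA (1.05 equiv), 4, THF, −78 °C; add 3, −78 → −40 °C; LDA (1.3 equiv), −78 → 0 °C; then 1 M HCl
Reagents that add atoms: none
Why: The lithium enolate of 4 adds in a conjugate sense to the doubly activated isopropylidene carbon of 3 (new quaternary CMe2–CH2 bond, the future C5–C4), giving the lithium enolate of β-keto ester 5; a second equivalent of LDA removes an acetyl proton to give the β-keto ester dianion, whose terminal carbon attacks the ethyl ester in a Dieckmann condensation (new CH2–C(=O) bond, the future C2–C3) and expels ethoxide. The sequence is the ester-enolate version of the tandem Michael–Claisen annulation used for 5,5-dimethylcyclohexane-1,3-diones. The six-membered ring closes by a 6-exo-trig acyl substitution (6-(enolexo) mode). The only stereocentre formed, C1 of 6, is an enolisable β-keto ester carbon, is obtained racemic and is erased in step 4, so no stereocontrol is needed here. The step needs 1,4- over 1,2-addition and addition over γ-deprotonation of 3: the two acceptor groups on the alkene, the reversibility of any 1,2-adduct on warming and the small unhindered acetate enolate should secure this, and the ester on the future spiro carbon keeps that carbon distinct from the acetate-derived CH2 in all later steps.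

**Step 3**
Reactants: 6 prop-2-en-1-yl 2,2-dimethyl-4,6-dioxocyclohexane-1-carboxylate
Product: 7 prop-2-en-1-yl 4-methoxy-2,2-dimethyl-6-oxocyclohex-4-ene-1-carboxylate
Conditions: HC(OMe)3, TsOH (cat.), MeOH (2 equiv), CH2Cl2, rt
Reagents that add atoms: trimethyl orthoformate, COC(OC)OC
Why: Acid-catalysed enol etherification of the cyclic 1,3-dione (vinylogous ester formation) under equilibrating conditions should place the methoxy group on the unhindered C4 oxygen, while the C6 carbonyl stays in the hydrogen-bonded β-keto ester enol; C1 of 7 is a labile racemic centre.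

**Step 4**
Reactants: 7 prop-2-en-1-yl 4-methoxy-2,2-dimethyl-6-oxocyclohex-4-ene-1-carboxylate
Product: 8 3-methoxy-5,5-dimethyl-6-methylidenecyclohex-2-en-1-one
Conditions: Pd(PPh3)4 (2 mol %), Et2NH (3 equiv), THF, rt; then (CH2O)n, AcOH (1 equiv), 50 °C
Reagents that add atoms: formaldehyde (as paraformaldehyde), C=O
Why: Tsuji–Trost deallylation (allyl transfer to diethylamine) unmasks the β-keto acid, and a decarboxylative Mannich reaction with the iminium ion of formaldehyde followed by loss of the amine should put the exocyclic methylene exactly on the former ester carbon; no stereocentre remains.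

**Step 5**
Reactants: 8 3-methoxy-5,5-dimethyl-6-methylidenecyclohex-2-en-1-one; 9 isoprene
Product: 10 (6S)-3-methoxy-5,5,9-trimethylspiro[5.5]undeca-2,8-dien-1-one
Conditions: chiral confined imidodiphosphorimidate (IDPi) Brønsted acid (2 mol %), 9 (5 equiv), CH2Cl2, −40 °C
Reagents that add atoms: none
Why: Brønsted acid-catalysed spirocyclising Diels–Alder reaction of the exocyclic enone with isoprene in the "para" orientation (methyl-bearing carbon 1,4 to the spiro carbon) closes ring B; the spiro stereocentre (6S) is set by the confined chiral counter-anion, which shields one face of the protonated enone.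

**Step 6**
Reactants: 10 (6S)-3-methoxy-5,5,9-trimethylspiro[5.5]undeca-2,8-dien-1-one
Product: 12 (6S)-1,5,5,9-tetramethylspiro[5.5]undeca-1,8-dien-3-one, via tertiary allylic alcohol 11 (not isolated)
Conditions: MeLi, CeCl3, THF, −78 °C; then 1 M HCl, THF, rt
Reagents that add atoms: methyllithium, [Li]C
Why: Stork–Danheiser transposition: cerium-mediated 1,2-addition of methyllithium to the hindered vinylogous ester carbonyl, then acid hydrolysis of the enol ether with loss of water, should give the 1-methyl enone; the spiro centre is not touched.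

**Step 7**
Reactants: 12 (6S)-1,5,5,9-tetramethylspiro[5.5]undeca-1,8-dien-3-one
Product: 13 (6S,8R,9S)-8,9-epoxy-1,5,5,9-tetramethylspiro[5.5]undec-1-en-3-one
Conditions: m-CPBA, NaHCO3, CH2Cl2, 0 °C
Reagents that add atoms: 3-chloroperoxybenzoic acid, O=C(OO)c1cccc(Cl)c1
Why: Prilezhaev epoxidation is chemoselective for the electron-rich trisubstituted ring B alkene over the enone, and the peracid should approach anti to the pseudo-axial C1 arm of ring A (the bulkier C5 gem-dimethyl arm sits pseudo-equatorial on the ring B half-chair), which sets C8 and C9.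

**Step 8**
Reactants: 13 (6S,8R,9S)-8,9-epoxy-1,5,5,9-tetramethylspiro[5.5]undec-1-en-3-one
Product: 14 (6S,8S,9S)-8-chloro-9-hydroxy-1,5,5,9-tetramethylspiro[5.5]undec-1-en-3-one
Conditions: LiCl (5 equiv), AcOH (3 equiv), THF, rt
Reagents that add atoms: lithium chloride, [Li+].[Cl-]
Why: Trans-diaxial (Fürst–Plattner) epoxide opening: in the half-chair that keeps C5 equatorial only attack at the secondary C8 leads directly to a chair, so chloride should enter at C8 with inversion and leave the tertiary C9–O bond intact, as in the HX opening of 5α,6α-epoxy steroids.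

**Step 9**
Reactants: 14 (6S,8S,9S)-8-chloro-9-hydroxy-1,5,5,9-tetramethylspiro[5.5]undec-1-en-3-one
Product: 15 (6S,8S,9S)-9-bromo-8-chloro-1,5,5,9-tetramethylspiro[5.5]undec-1-en-3-one
Conditions: TMSBr (3 equiv), CH2Cl2, −20 → 0 °C
Reagents that add atoms: bromotrimethylsilane, C[Si](C)(C)Br
Why: Ionisation of the tertiary alcohol is assisted by the anti-periplanar C8 chlorine (chloronium ion), and bromide should open the bridged ion at the tertiary C9 from the face the oxygen left, an SN1 substitution with net retention that gives the trans-diaxial bromochloride.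

**Step 10**
Reactants: 15 (6S,8S,9S)-9-bromo-8-chloro-1,5,5,9-tetramethylspiro[5.5]undec-1-en-3-one
Product: 17 (4R,6R,8S,9S)-4,9-dibromo-8-chloro-1,5,5,9-tetramethylspiro[5.5]undec-1-en-3-one, via silyl dienol ether 16 (not isolated)
Conditions: LiHMDS, TMSCl, THF, −78 °C; then NBS, THF, −78 → 0 °C
Reagents that add atoms: N-bromosuccinimide, O=C1CCC(=O)N1Br
Why: Kinetic α'-deprotonation and silylation give the cross-conjugated silyl dienol ether, which NBS should brominate at C4 (electrophilic α-halogenation of an enol ether) from the face anti to the pseudo-axial ring B methylene on the spiro carbon; this facial preference is the least secure stereochemical call of the route, and the C4 epimer would be separable.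

**Step 11**
Reactants: 17 (4R,6R,8S,9S)-4,9-dibromo-8-chloro-1,5,5,9-tetramethylspiro[5.5]undec-1-en-3-one
Product: 18 (3S,4R,6R,8S,9S)-4,9-dibromo-8-chloro-1,5,5,9-tetramethylspiro[5.5]undec-1-en-3-ol
Conditions: DIBAL-H, CH2Cl2, −78 °C; Rochelle salt work-up
Reagents that add atoms: none
Why: 1,2-Reduction of the α'-bromo enone; hydride should attack the carbonyl anti to the adjacent axial C–Br bond (Cornforth/polar Felkin–Anh control), giving the cis-bromohydrin (3S) without touching the alkyl halides at −78 °C.

**Compound list**
1 | prop-2-en-1-yl 3-oxobutanoate (allyl acetoacetate) | CC(=O)CC(=O)OCC=C | starting material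
2 | acetone | CC(C)=O | starting material
3 | prop-2-en-1-yl 2-acetyl-3-methylbut-2-enoate | CC(=O)C(=C(C)C)C(=O)OCC=C | intermediate
4 | ethyl acetate | CCOC(C)=O | starting material
5 | 5-ethyl 1-(prop-2-en-1-yl) 2-acetyl-3,3-dimethylpentanedioate (racemic, formed as its lithium enolate) | CCOC(=O)CC(C)(C)C(C(C)=O)C(=O)OCC=C | intermediate
6 | prop-2-en-1-yl 2,2-dimethyl-4,6-dioxocyclohexane-1-carboxylate (racemic, enolised) | C=CCOC(=O)C1C(=O)CC(=O)CC1(C)C | intermediate
7 | prop-2-en-1-yl 4-methoxy-2,2-dimethyl-6-oxocyclohex-4-ene-1-carboxylate (racemic) | C=CCOC(=O)C1C(=O)C=C(OC)CC1(C)C | intermediate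
8 | 3-methoxy-5,5-dimethyl-6-methylidenecyclohex-2-en-1-one | COC1=CC(=O)C(=C)C(C)(C)C1 | intermediate
9 | isoprene (2-methylbuta-1,3-diene) | C=CC(C)=C | starting material
10 | (6S)-3-methoxy-5,5,9-trimethylspiro[5.5]undeca-2,8-dien-1-one | O=C1C=C(OC)CC(C)(C)[C@@]12CCC(C)=CC2 | intermediate
11 | (6S)-3-methoxy-1,5,5,9-tetramethylspiro[5.5]undeca-2,8-dien-1-ol (C1 epimers) | CC1(O)C=C(OC)CC(C)(C)[C@@]12CCC(C)=CC2 | intermediate
12 | (6S)-1,5,5,9-tetramethylspiro[5.5]undeca-1,8-dien-3-one | CC1=CC(=O)CC(C)(C)[C@@]12CCC(C)=CC2 | intermediate
13 | (6S,8R,9S)-8,9-epoxy-1,5,5,9-tetramethylspiro[5.5]undec-1-en-3-one | CC1=CC(=O)CC(C)(C)[C@@]12CC[C@]3(C)O[C@@H]3C2 | intermediate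
14 | (6S,8S,9S)-8-chloro-9-hydroxy-1,5,5,9-tetramethylspiro[5.5]undec-1-en-3-one | CC1=CC(=O)CC(C)(C)[C@@]12CC[C@](C)(O)[C@@H](Cl)C2 | intermediate
15 | (6S,8S,9S)-9-bromo-8-chloro-1,5,5,9-tetramethylspiro[5.5]undec-1-en-3-one | CC1=CC(=O)CC(C)(C)[C@@]12CC[C@](C)(Br)[C@@H](Cl)C2 | intermediate
16 | {[(6R,8S,9S)-9-bromo-8-chloro-1,5,5,9-tetramethylspiro[5.5]undeca-1,3-dien-3-yl]oxy}trimethylsilane | CC1=CC(O[Si](C)(C)C)=CC(C)(C)[C@@]12CC[C@](C)(Br)[C@@H](Cl)C2 | intermediate
17 | (4R,6R,8S,9S)-4,9-dibromo-8-chloro-1,5,5,9-tetramethylspiro[5.5]undec-1-en-3-one | CC1=CC(=O)[C@H](Br)C(C)(C)[C@@]12CC[C@](C)(Br)[C@@H](Cl)C2 | intermediate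
18 | (3S,4R,6R,8S,9S)-4,9-dibromo-8-chloro-1,5,5,9-tetramethylspiro[5.5]undec-1-en-3-ol | CC1=C[C@H](O)[C@H](Br)C(C)(C)[C@@]12CC[C@](C)(Br)[C@@H](Cl)C2 | target

Total step count: 11
Longest linear sequence: 11 steps (1 → 18)

**Steps most likely to fail**

1. Step 2 (key step). What may go wrong: the basic lithium enolate removes a γ-proton from an allylic methyl group of 3 faster than it adds, so that the dienolate of 3 and ethyl acetate are returned. The fallback sets out from 3 and comes back at 6, still in one flask and still forming both bonds in one operation: a non-basic zinc enolate replaces the lithium enolate as the two-carbon donor. Methyl bromoacetate and activated zinc (Reformatsky reagent, THF) should add 1,4 to 3 to give the zinc enolate of 5-methyl 1-(prop-2-en-1-yl) 2-acetyl-3,3-dimethylpentanedioate F1, and LiHMDS (2.2 equiv) added to the same flask should form the dianion and close the ring by Dieckmann condensation to 6.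

2. Step 5. What may go wrong: the vinylogous ester carbonyl activates the exocyclic alkene less than a simple ketone would, so the cycloaddition may be slow, isoprene may oligomerise under the strong acid, or the facial discrimination may be low. The fallback sets out from 7 (bypassing steps 4 and 5) and comes back at 10, using the allyl β-keto ester that is already in place. C-Alkylation of 7 with 4-iodo-2-methylbut-1-ene (Cs2CO3, DMF) should give racemic prop-2-en-1-yl 4-methoxy-2,2-dimethyl-1-(3-methylbut-3-en-1-yl)-6-oxocyclohex-4-ene-1-carboxylate F2. Palladium-catalysed decarboxylative asymmetric allylic alkylation (Pd2(dba)3, t-Bu-PHOX ligand of the appropriate hand, toluene) should then give (6S)-3-methoxy-5,5-dimethyl-6-(3-methylbut-3-en-1-yl)-6-(prop-2-en-1-yl)cyclohex-2-en-1-one F3. Ring-closing metathesis (Grubbs II, CH2Cl2, 40 °C) between the allyl and the 3-methylbut-3-enyl termini closes ring B to 10.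

3. Step 9. What may go wrong: the cation formed on ionisation loses a proton (E1) or the halogens scramble through the chloronium ion before bromide is captured. The fallback sets out from 14 and comes back at 15 by elimination followed by hydrobromination. Deliberate anti-elimination with SOCl2/pyridine (0 °C) should give the allylic chloride (6S,8S)-8-chloro-1,5,5,9-tetramethylspiro[5.5]undeca-1,9-dien-3-one F4, possibly with its exocyclic isomer (6S,8S)-8-chloro-1,5,5-trimethyl-9-methylidenespiro[5.5]undec-1-en-3-one F5. Markovnikov addition of anhydrous HBr in CH2Cl2 at −40 °C to either isomer should then give 15, since the high bromide concentration and low temperature favour capture at C9 anti to the chlorine.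

**Further compounds**
F1 | step 2 | 5-methyl 1-(prop-2-en-1-yl) 2-acetyl-3,3-dimethylpentanedioate | COC(=O)CC(C)(C)C(C(C)=O)C(=O)OCC=C
F2 | step 5 | prop-2-en-1-yl 4-methoxy-2,2-dimethyl-1-(3-methylbut-3-en-1-yl)-6-oxocyclohex-4-ene-1-carboxylate (racemic) | C=CCOC(=O)C1(CCC(C)=C)C(=O)C=C(OC)CC1(C)C
F3 | step 5 | (6S)-3-methoxy-5,5-dimethyl-6-(3-methylbut-3-en-1-yl)-6-(prop-2-en-1-yl)cyclohex-2-en-1-one | O=C1C=C(OC)CC(C)(C)[C@@]1(CC=C)CCC(C)=C
F4 | step 9 | (6S,8S)-8-chloro-1,5,5,9-tetramethylspiro[5.5]undeca-1,9-dien-3-one | CC1=CC(=O)CC(C)(C)[C@@]12CC=C(C)[C@@H](Cl)C2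
F5 | step 9 | (6S,8S)-8-chloro-1,5,5-trimethyl-9-methylidenespiro[5.5]undec-1-en-3-one | CC1=CC(=O)CC(C)(C)[C@@]12CCC(=C)[C@@H](Cl)C2
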